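Abbreviations: MOM = methoxymethyl; TBS = tert-butyldimethylsilyl; Ipc = isopinocampheyl; TRIP = 3,3′-bis(2,4,6-triisopropylphenyl)-1,1′-binaphthyl-2,2′-diyl hydrogen phosphate; dppp = 1,3-bis(diphenylphosphino)propane. Ring A is the oxygenated core ring, ring B the aryl of the enone, ring C the aryl on C7, ring D the aryl on C1; chain atoms C1–C7 are counted from ring D.

## The problem

Target 27 is a 2′-hydroxychalcone whose ring A (2,4-dihydroxy-6-methoxyphenyl) carries, on the carbon between its two hydroxyls, C7 of an (E)-1,7-bis(4-hydroxyphenyl)hept-5-en-3-ol chain. No ring has to be closed: four benzene rings must be joined in the right positions through one enone and one seven-carbon chain. Ring A is pentasubstituted, with the acyl group between the methoxy carbon and a hydroxyl carbon, and C7 between the two hydroxyl carbons and para to the methoxy group. There are two stereocentres, C7 (S, a doubly benzylic and allylic methine) and C3 (R, a secondary carbinol). They stand in a 1,5-relationship across the E C5=C6 alkene, too far apart for one to control the other, so each needs its own catalyst. The molecule is fragile in three ways: Lewis or strong Brønsted acid can ionise the bond between C7 and the phloroglucinol-type ring A or shift the alkene, strong base can deprotonate C7, and an enone next to a free ortho hydroxyl closes to a flavanone in base or hot acid. The textbook chalcone syntheses (Friedel–Crafts acylation, base-mediated aldol condensation) are therefore both badly matched to this target. The enabling feature is that ring A without its enone is a 2-substituted 5-methoxyresorcinol with local twofold symmetry: its two CH positions are equivalent, each between the methoxy carbon and an oxygenated carbon. One halogenation therefore marks the enone position without ambiguity, and the C(=O)–CH=CH–ring B unit can be added there as carbon monoxide plus a styrene.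

## Retrosynthesis

**27 ⇒ 26 ⇒ 25 (unmasking).** Only O–Si and O–CH2OMe bonds are cut. Five phenols and one alcohol must be masked in the metal-mediated steps. The two ring A oxygens carry MOM groups, which are needed anyway as directing groups and to keep ring A symmetric; every other oxygen carries TBS. Fluoride comes first (25 to 26), while the 2′-oxygen is still capped and the enone cannot cyclise. Methanolic HCl at room temperature then takes 26 to 27.

**25 ⇒ 20 + 24 + 23 (key disconnection).** The ring A–C(=O) and C(=O)–CH bonds are cut together, giving aryl iodide 20, carbon monoxide 24 and styrene 23. The neighbouring cuts are worse for this target: cutting the CH=CH bond leads to an aldol condensation in base beside an ortho oxygen, and cutting only the ring A–C(=O) bond leads to a Lewis-acid acylation that endangers C7. The three-component cut leaves a gas, a one-step styrene and an iodide that holds all the stereochemistry. The forward reaction must let CO insertion outrun direct arylation of the styrene and must give the linear E enone.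

**20 ⇒ 19 ⇒ 18 (iodide and symmetry).** The carbon–iodine bond and one O–MOM bond are cut. Bis-MOM ether 19 has a twofold-symmetric ring A, so mono-iodination can give only 20, whichever open position reacts. Phenol 18 is capped to restore that symmetry and to keep a free ortho hydroxyl away from the acylpalladium intermediate.

**18 ⇒ 9 + 16 (via 17; the C7 stereocentre).** The C7–C6 bond is cut. An ortho-quinone methide 17, released from ethyl ether 9, is the C7 electrophile, and its anchoring phenol is one of the ring A hydroxyls. Alkenylboronate 16 brings C1–C6 with the E alkene and C3 in place. Cutting C7–ring A instead would mean a Friedel–Crafts reaction of a phloroglucinol on an allyl cation, which is racemic and regiochemically loose at both partners. Both precursors are one aromatic ring simpler than 18. The forward step must control the face of 17 by catalyst alone, since C3 is too remote to help.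

**9 ⇒ 8 ⇒ 5 + 7 (from 6); 5 ⇒ 4 ⇒ 2 (via 3) ⇒ 1 (ring A/ring C half).** The C7–ring C bond is cut to aldehyde 5 and Grignard reagent 7, made from bromide 6. The C7–ring A bond goes back to formylation of aryllithium 3, generated from bis-MOM ether 2 at the one carbon flanked by two MOM ethers. This is where the ring A substitution pattern is fixed; electrophilic formylation of 1 would give mixtures. One MOM group of 4 is then removed to give the phenol of 5 that later drives quinone-methide formation. Starting material 1 is 5-methoxyresorcinol.

**16 ⇒ 14 (via 15) ⇒ 13 ⇒ 12 ⇒ 11 ⇒ 10 (C1–C6 half).** The C6–B bond is cut by hydroboration of terminal alkyne 14, which guarantees the E geometry. The C3–C4 bond is cut by catalytic asymmetric propargylation of aldehyde 12, which sets C3 and delivers the alkyne in one step; an allylation would need further steps to reach an alkenylboron. Aldehyde 12 comes from commercial ester 10 by silylation (11) and partial reduction.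

**23 ⇒ 21 (via 22).** The styrene partner is made from 4-acetoxystyrene 21 by acetate methanolysis and immediate silylation of 4-ethenylphenol 22.

## Roads not taken

Alternative 1: Ring A itself is cut, into 3-methoxycyclobutenone A1 and a triisopropylsiloxyalkyne A2 that already carries C7 and the whole chain. Heating them would open A1 to a vinylketene, add it across the alkyne, and after a second electrocyclic opening and a six-electron closure give phenol A3. Its merit is that the mechanism places all five ring A substituents and differentiates the two oxygens (one free, one silylated). For this target the differentiation is unnecessary, since both end as hydroxyls. The weak points are serious. In A2, C7 is propargylic, benzylic and allylic at once, hence very acidic and prone to allene or enyne isomerisation, yet siloxyalkynes are made under strongly basic conditions and the benzannulation needs prolonged heating. No obvious method sets that centre as one enantiomer. A3 still lacks the enone, so an acylation or a halogenation and carbonylation must follow; this route replaces only the preparation of 18, not the key step. The chosen plan sets C7 on a robust, purchased arene by catalyst control and needs no ring synthesis. Where Alternative 1 is better is in regiochemical certainty without reliance on directed lithiation and selective mono-deprotection (steps 2 and 3); against that stand its fragile alkyne and its extra steps to A1 and A2.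

Alternative 2: The C3–C4 and C7–ring C bonds are cut at once. A zerovalent nickel catalyst with a chiral ligand would unite the ring A butadiene A4, aldehyde 12 and the ring C boronic acid A5 to give homoallylic alcohol A6, leaving the E C5=C6 alkene. In step economy this is clearly superior: three simple pieces give the whole chain and both stereocentres in one step, and silylation of A6 would give 19 directly, replacing steps 3–5 and 8–12. The weak points are selectivity. After oxidative cyclisation the allylnickel unit spans C5–C7, and aryl transfer must occur at C7, the terminus hindered by the di-ortho-substituted ring A. Transfer at C5 instead keeps the C6=C7 alkene conjugated with ring A and is the likelier outcome. One ligand would also have to fix the absolute configuration at C3 and the 1,5-relationship to C7 through an allylmetal intermediate that can equilibrate; if the intrinsic preference gave the wrong diastereomer, nothing could be adjusted. The chosen plan is longer, but it sets C3 and C7 in two separate catalyst-controlled steps, each correctable by changing one catalyst antipode. Alternative 2 is an alternative front end, not an alternative endgame, since A6 would still need the iodination and the carbonylative coupling.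

Alternative 3: Ring A is cut at one C–C bond and traced to an open-chain O-methylated triketide ester A7 bearing the C7 chain on the carbon between ester and ketone. Alkoxide would make the methylene between the enol ether carbon and the methyl ketone attack the ester carbonyl, and aromatisation would give acetophenone A8. Its merits are real: the chain encodes the methoxy position, the acetyl group arrives with the ring, and no palladium, iodide or CO pressure is needed. The weak points lie before and after the key step. A7 requires attaching a secondary diaryl-allyl unit to a 1,3-dicarbonyl carbon with control of C7, for which only ionising, racemising alkylations are evident. The polycarbonyl chain can also close by aldol or pyrone-forming modes, and aryl silyl ethers do not survive alkoxide. From A8 the enone would have to be raised by aldol condensation in base beside free ortho hydroxyls, the very setting that gives flavanones, so extra protection steps return. The chosen plan keeps every phenol masked while the enone forms under weakly basic, non-acidic conditions, and it buys ring A instead of building it. What it must set against the operational simplicity of an aldol endgame is a demanding carbonylation of a hindered aryl iodide.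

Key step: step 15

Assumption: the sense of induction of (S)-TRIP in step 8 and of (R)-3,3′-dibromo-1,1′-bi-2-naphthol in step 11 is assigned by analogy with the accepted closed transition-state models for these catalyst families; should either deliver the opposite configuration, its mirror-image catalyst is used and nothing else in the route changes.

## Route

Step 1
Reactants: 1 5-methoxyresorcinol
Product: 2 1-methoxy-3,5-bis(methoxymethoxy)benzene
Conditions: MOMCl (2.5 equiv), i-Pr2NEt, CH2Cl2, 0 °C → rt
Reagents that add atoms: chloromethyl methyl ether, COCCl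
Why: Double O-alkylation of the phenols under amine base (Williamson-type etherification); the MOM ethers protect the phenols and are the directing groups for step 2.

Step 2
Reactants: 2 1-methoxy-3,5-bis(methoxymethoxy)benzene
Product: 4 4-methoxy-2,6-bis(methoxymethoxy)benzaldehyde, via aryllithium 3 (not isolated)
Conditions: n-BuLi, TMEDA, THF, 0 °C; then DMF, 0 °C → rt; aq. NH4Cl
Reagents that add atoms: N,N-dimethylformamide, CN(C)C=O
Why: Directed ortho-metalation removes the one proton flanked by two MOM ethers, the only site held by two strong directing groups, and DMF formylates aryllithium 3; this fixes the future C7 carbon between the two future hydroxyls and para to the methoxy group.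

Step 3
Reactants: 4 4-methoxy-2,6-bis(methoxymethoxy)benzaldehyde
Product: 5 2-hydroxy-4-methoxy-6-(methoxymethoxy)benzaldehyde
Conditions: HCl (cat.), MeOH, 0 °C → rt, stopped at mono-cleavage; aq. NaHCO3
Reagents that add atoms: none
Why: Selective acid-catalysed cleavage of one of two equivalent MOM ethers ortho to a carbonyl, a known desymmetrising deprotection; the freed phenol chelates the formyl oxygen, which then no longer assists cleavage of the second acetal, and any dimethyl acetal of the aldehyde reverts on aqueous work-up.

Step 4
Reactants: 5 2-hydroxy-4-methoxy-6-(methoxymethoxy)benzaldehyde; 6 (4-bromophenoxy)(tert-butyl)dimethylsilane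
Product: 8 2-[{4-[(TBS)oxy]phenyl}(hydroxy)methyl]-5-methoxy-3-(methoxymethoxy)phenol (racemic), via arylmagnesium bromide 7 (not isolated)
Conditions: 6, Mg, THF, reflux; then 5 (7 in 2.3 equiv), THF, 0 °C → rt; aq. NH4Cl; used without chromatography
Reagents that add atoms: none
Why: Grignard addition to an aldehyde; the first equivalent of 7 is consumed by the phenol, and the resulting phenoxide ArOMgBr chelates the formyl group for attack by the second equivalent. The carbinol centre is racemic, which is irrelevant because it becomes planar in step 11.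

Step 5
Reactants: 8 2-[{4-[(TBS)oxy]phenyl}(hydroxy)methyl]-5-methoxy-3-(methoxymethoxy)phenol
Product: 9 2-[{4-[(TBS)oxy]phenyl}(ethoxy)methyl]-5-methoxy-3-(methoxymethoxy)phenol (racemic)
Conditions: EtOH, PPTS (cat.), rt
Reagents that add atoms: ethanol, CCO
Why: Acid-catalysed SN1 etherification through the strongly stabilised ortho-hydroxybenzhydryl cation, trapped by solvent ethanol; PPTS at room temperature should spare the MOM and aryl silyl ethers, and the ethyl ether is the storable quinone-methide precursor for step 11.

Step 6
Reactants: 10 methyl 3-(4-hydroxyphenyl)propanoate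
Product: 11 methyl 3-{4-[(TBS)oxy]phenyl}propanoate
Conditions: TBSCl, imidazole, DMF, rt
Reagents that add atoms: tert-butyldimethylsilyl chloride, CC(C)(C)[Si](C)(C)Cl
Why: Standard silylation of a phenol; the ester is untouched.

Step 7
Reactants: 11 methyl 3-{4-[(TBS)oxy]phenyl}propanoate
Product: 12 3-{4-[(TBS)oxy]phenyl}propanal
Conditions: i-Bu2AlH (1.05 equiv), CH2Cl2, –78 °C; MeOH, then aq. potassium sodium tartrate
Reagents that add atoms: none
Why: Partial reduction of a methyl ester to the aldehyde at –78 °C, where the tetrahedral aluminium alkoxide persists until the quench; unbranched 3-arylpropanoates are routine substrates.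

Step 8
Reactants: 12 3-{4-[(TBS)oxy]phenyl}propanal
Product: 13 (3R)-1-{4-[(TBS)oxy]phenyl}hex-5-yn-3-ol
Conditions: allenylboronic acid pinacol ester, (S)-TRIP (5 mol %), 4 Å MS, toluene, –20 °C; aqueous work-up
Reagents that add atoms: allenylboronic acid pinacol ester, C=C=CB1OC(C)(C)C(C)(C)O1
Why: Chiral phosphoric acid-catalysed propargylation of an aldehyde by an allenylboronate through a six-membered chair transition state (SE2′ transfer gives the homopropargylic alcohol). The (S)-acid binds the boronate oxygen and the formyl hydrogen and exposes the aldehyde face that gives the 3R carbinol, C3 of the target.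

Step 9
Reactants: 13 (3R)-1-{4-[(TBS)oxy]phenyl}hex-5-yn-3-ol
Product: 14 tert-butyl{[(3R)-1-{4-[(TBS)oxy]phenyl}hex-5-yn-3-yl]oxy}dimethylsilane
Conditions: TBSCl, imidazole, DMF, rt
Reagents that add atoms: tert-butyldimethylsilyl chloride, CC(C)(C)[Si](C)(C)Cl
Why: Standard silylation of a secondary alcohol; it removes the protic group before hydroboration and gives all silyl ethers one set of cleavage conditions.

Step 10
Reactants: 14 tert-butyl{[(3R)-1-{4-[(TBS)oxy]phenyl}hex-5-yn-3-yl]oxy}dimethylsilane
Product: 16 diethyl [(1E,4R)-4-[(TBS)oxy]-6-{4-[(TBS)oxy]phenyl}hex-1-en-1-yl]boronate, via alkenyldiisopinocampheylborane 15 (not isolated)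
Conditions: (–)-(Ipc)2BH (pre-formed from (+)-α-pinene), THF, –25 → 0 °C; then CH3CHO (excess), 0 → 40 °C; volatiles removed, used crude
Reagents that add atoms: diisopinocampheylborane, B([C@@H]1C[C@@H]2C[C@H]([C@H]1C)C2(C)C)[C@@H]1C[C@@H]2C[C@H]([C@H]1C)C2(C)C; acetaldehyde, CC=O
Why: Syn hydroboration of the terminal alkyne by the hindered dialkylborane puts boron on the terminal carbon and gives only the E alkenylborane 15. Acetaldehyde then expels both isopinocampheyl groups as α-pinene, a known dealkylative route to diethyl alkenylboronates, giving the acyclic boronate that can exchange with the biphenol catalyst.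

Step 11
Reactants: 9 2-[{4-[(TBS)oxy]phenyl}(ethoxy)methyl]-5-methoxy-3-(methoxymethoxy)phenol; 16 diethyl [(1E,4R)-4-[(TBS)oxy]-6-{4-[(TBS)oxy]phenyl}hex-1-en-1-yl]boronate
Product: 18 2-[(1S,2E,5R)-5-[(TBS)oxy]-1,7-bis{4-[(TBS)oxy]phenyl}hept-2-en-1-yl]-5-methoxy-3-(methoxymethoxy)phenol, via ortho-quinone methide 17 (not isolated)
Conditions: (R)-3,3′-dibromo-1,1′-bi-2-naphthol (15 mol %), 16 (1.5 equiv), 4 Å MS, toluene, 40–60 °C; aqueous work-up
Reagents that add atoms: none
Why: Chiral biphenol-catalysed conjugate addition of an alkenylboronate to an ortho-quinone methide. Loss of ethanol from 9 gives 17; the biphenol exchanges for ethoxide on boron to give a more Lewis acidic chiral boronate, which binds the quinone-methide oxygen and transfers the alkenyl group to the exocyclic carbon through a closed transition state with retention of the E geometry. The C7 stereocentre (S) is set by the catalyst alone, the C3 silyl ether being too remote to interfere.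

Step 12
Reactants: 18 2-[(1S,2E,5R)-5-[(TBS)oxy]-1,7-bis{4-[(TBS)oxy]phenyl}hept-2-en-1-yl]-5-methoxy-3-(methoxymethoxy)phenol
Product: 19 2-[(1S,2E,5R)-5-[(TBS)oxy]-1,7-bis{4-[(TBS)oxy]phenyl}hept-2-en-1-yl]-5-methoxy-1,3-bis(methoxymethoxy)benzene
Conditions: MOMCl, i-Pr2NEt, n-Bu4NI (cat.), CH2Cl2, 0 → 40 °C
Reagents that add atoms: chloromethyl methyl ether, COCCl
Why: O-alkylation of the hindered phenol under amine base, which spares the aryl silyl ethers; it restores the twofold symmetry of ring A and masks the phenol that would otherwise intercept the acylpalladium intermediate of step 15.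

Step 13
Reactants: 19 2-[(1S,2E,5R)-5-[(TBS)oxy]-1,7-bis{4-[(TBS)oxy]phenyl}hept-2-en-1-yl]-5-methoxy-1,3-bis(methoxymethoxy)benzene
Product: 20 2-[(1S,2E,5R)-5-[(TBS)oxy]-1,7-bis{4-[(TBS)oxy]phenyl}hept-2-en-1-yl]-4-iodo-5-methoxy-1,3-bis(methoxymethoxy)benzene
Conditions: NIS (1.05 equiv), MeCN/CH2Cl2, 0 °C → rt, dark
Reagents that add atoms: N-iodosuccinimide, O=C1CCC(=O)N1I
Why: Electrophilic aromatic iodination; the tri-oxygenated ring A is far more nucleophilic than the mono-silyloxy rings C and D or the disubstituted alkene, and its two open positions are equivalent, so one equivalent should give a single mono-iodide without added acid.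

Step 14
Reactants: 21 4-acetoxystyrene
Product: 23 tert-butyl(4-ethenylphenoxy)dimethylsilane, via 4-ethenylphenol 22 (not isolated)
Conditions: K2CO3 (0.1 equiv), MeOH, 0 °C → rt; solvent exchange; TBSCl, imidazole, DMF, rt
Reagents that add atoms: tert-butyldimethylsilyl chloride, CC(C)(C)[Si](C)(C)Cl
Why: Base-catalysed methanolysis of the aryl acetate releases 4-ethenylphenol, which is silylated at once to forestall its polymerisation; both operations are routine.

Step 15
Reactants: 20 2-[(1S,2E,5R)-5-[(TBS)oxy]-1,7-bis{4-[(TBS)oxy]phenyl}hept-2-en-1-yl]-4-iodo-5-methoxy-1,3-bis(methoxymethoxy)benzene; 23 tert-butyl(4-ethenylphenoxy)dimethylsilane; 24 carbon monoxide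
Product: 25 (2E)-1-{3-[(1S,2E,5R)-5-[(TBS)oxy]-1,7-bis{4-[(TBS)oxy]phenyl}hept-2-en-1-yl]-6-methoxy-2,4-bis(methoxymethoxy)phenyl}-3-{4-[(TBS)oxy]phenyl}prop-2-en-1-one
Conditions: Pd(OAc)2 (5 mol %), dppp (10 mol %), NEt3 (3 equiv), 23 (2 equiv), CO (10 bar), 1,4-dioxane, 100 °C
Reagents that add atoms: none
Why: Carbonylative Heck coupling, a reaction type known for aryl iodides and triflates with styrenes as a route to chalcones. Zerovalent palladium, formed in situ from Pd(OAc)2 and dppp, adds oxidatively to the carbon–iodine bond of 20; CO inserts to give the aroylpalladium species, styrene 23 inserts with the acyl group on its terminal carbon and palladium on the benzylic carbon, and syn β-hydride elimination releases the E enone while NEt3 takes up HI and returns zerovalent palladium. Two skeletal bonds form (ring A–C(=O) and C(=O)–CH); no ring closes and no stereocentre is created, C7 and C3 being spectators under these non-acidic, weakly basic conditions. The step needs carbonylation to outrun direct arylation of the styrene, and CO pressure, the chelating bisphosphine and the two ortho substituents, which slow alkene insertion into the aryl–palladium bond but favour acyl formation, are expected to secure this. The position of the enone on ring A is fixed by the iodine, itself unambiguous through the symmetry of 19, and the linear enone follows from the electronic bias of the styrene. The internal C5=C6 alkene should not compete, because it is 1,2-disubstituted and cannot reach the meta-disposed palladium centre intramolecularly. All phenols are masked, so the acylpalladium intermediate cannot be diverted to an ester or a flavone.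

Step 16
Reactants: 25 fully protected chalcone (bis-MOM, tetrakis-TBS)
Product: 26 (2E)-1-{3-[(1S,2E,5R)-5-hydroxy-1,7-bis(4-hydroxyphenyl)hept-2-en-1-yl]-6-methoxy-2,4-bis(methoxymethoxy)phenyl}-3-(4-hydroxyphenyl)prop-2-en-1-one
Conditions: n-Bu4NF (6 equiv), AcOH (6 equiv), THF, 0 °C → rt
Reagents that add atoms: none
Why: Fluoride-mediated cleavage of the three aryl and one alkyl silyl ethers, buffered with acetic acid; with the 2′-oxygen still capped as its MOM ether the enone cannot close to a flavanone under these mildly basic conditions.

Step 17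
Reactants: 26 bis-MOM chalcone tetraol
Product: 27 (2E)-1-{2,4-dihydroxy-3-[(1S,2E,5R)-5-hydroxy-1,7-bis(4-hydroxyphenyl)hept-2-en-1-yl]-6-methoxyphenyl}-3-(4-hydroxyphenyl)prop-2-en-1-one
Conditions: HCl (ca. 1 M in MeOH), 0 °C → rt
Reagents that add atoms: none
Why: Acid-catalysed acetal exchange removes the two MOM ethers, which are activated by the ortho and para acyl group and should cleave at room temperature, conditions that 2′-hydroxy-6′-methoxychalcones are known to tolerate without flavanone closure; C7 and C3 are not touched, and the product is the target.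

## Compound list

1 | 5-methoxyresorcinol (5-methoxybenzene-1,3-diol) | COc1cc(O)cc(O)c1 | starting material
2 | 1-methoxy-3,5-bis(methoxymethoxy)benzene | COc1cc(OCOC)cc(OCOC)c1 | intermediate
3 | [4-methoxy-2,6-bis(methoxymethoxy)phenyl]lithium (not isolated) | COc1cc(OCOC)c([Li])c(OCOC)c1 | intermediate
4 | 4-methoxy-2,6-bis(methoxymethoxy)benzaldehyde | COc1cc(OCOC)c(C=O)c(OCOC)c1 | intermediate
5 | 2-hydroxy-4-methoxy-6-(methoxymethoxy)benzaldehyde | COc1cc(O)c(C=O)c(OCOC)c1 | intermediate
6 | (4-bromophenoxy)(tert-butyl)dimethylsilane | CC(C)(C)[Si](C)(C)Oc1ccc(Br)cc1 | starting material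
7 | {4-[(tert-butyldimethylsilyl)oxy]phenyl}magnesium bromide (not isolated) | CC(C)(C)[Si](C)(C)Oc1ccc([Mg]Br)cc1 | intermediate
8 | 2-[{4-[(tert-butyldimethylsilyl)oxy]phenyl}(hydroxy)methyl]-5-methoxy-3-(methoxymethoxy)phenol, racemic | COc1cc(O)c(C(O)c2ccc(O[Si](C)(C)C(C)(C)C)cc2)c(OCOC)c1 | intermediate
9 | 2-[{4-[(tert-butyldimethylsilyl)oxy]phenyl}(ethoxy)methyl]-5-methoxy-3-(methoxymethoxy)phenol, racemic | CCOC(c1ccc(O[Si](C)(C)C(C)(C)C)cc1)c1c(O)cc(OC)cc1OCOC | intermediate
10 | methyl 3-(4-hydroxyphenyl)propanoate | COC(=O)CCc1ccc(O)cc1 | starting material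
11 | methyl 3-{4-[(tert-butyldimethylsilyl)oxy]phenyl}propanoate | COC(=O)CCc1ccc(O[Si](C)(C)C(C)(C)C)cc1 | intermediate
12 | 3-{4-[(tert-butyldimethylsilyl)oxy]phenyl}propanal | O=CCCc1ccc(O[Si](C)(C)C(C)(C)C)cc1 | intermediate
13 | (3R)-1-{4-[(tert-butyldimethylsilyl)oxy]phenyl}hex-5-yn-3-ol | C#CC[C@H](O)CCc1ccc(O[Si](C)(C)C(C)(C)C)cc1 | intermediate
14 | tert-butyl{[(3R)-1-{4-[(tert-butyldimethylsilyl)oxy]phenyl}hex-5-yn-3-yl]oxy}dimethylsilane | C#CC[C@H](O[Si](C)(C)C(C)(C)C)CCc1ccc(O[Si](C)(C)C(C)(C)C)cc1 | intermediate
15 | [(1E,4R)-4-[(tert-butyldimethylsilyl)oxy]-6-{4-[(tert-butyldimethylsilyl)oxy]phenyl}hex-1-en-1-yl]di(isopinocampheyl)borane, Ipc groups from (+)-α-pinene (not isolated) | B(/C=C/C[C@H](O[Si](C)(C)C(C)(C)C)CCc1ccc(O[Si](C)(C)C(C)(C)C)cc1)([C@@H]1C[C@@H]2C[C@H]([C@H]1C)C2(C)C)[C@@H]1C[C@@H]2C[C@H]([C@H]1C)C2(C)C | intermediate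
16 | diethyl [(1E,4R)-4-[(tert-butyldimethylsilyl)oxy]-6-{4-[(tert-butyldimethylsilyl)oxy]phenyl}hex-1-en-1-yl]boronate | CCOB(OCC)/C=C/C[C@H](O[Si](C)(C)C(C)(C)C)CCc1ccc(O[Si](C)(C)C(C)(C)C)cc1 | intermediate
17 | 6-({4-[(tert-butyldimethylsilyl)oxy]phenyl}methylidene)-3-methoxy-5-(methoxymethoxy)cyclohexa-2,4-dien-1-one, exocyclic geometry unassigned (not isolated) | O=C1C=C(OC)C=C(OCOC)C1=Cc1ccc(O[Si](C)(C)C(C)(C)C)cc1 | intermediate
18 | 2-[(1S,2E,5R)-5-[(tert-butyldimethylsilyl)oxy]-1,7-bis{4-[(tert-butyldimethylsilyl)oxy]phenyl}hept-2-en-1-yl]-5-methoxy-3-(methoxymethoxy)phenol | COc1cc(OCOC)c([C@@H](/C=C/C[C@H](O[Si](C)(C)C(C)(C)C)CCc2ccc(O[Si](C)(C)C(C)(C)C)cc2)c2ccc(O[Si](C)(C)C(C)(C)C)cc2)c(O)c1 | intermediate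
19 | 2-[(1S,2E,5R)-5-[(tert-butyldimethylsilyl)oxy]-1,7-bis{4-[(tert-butyldimethylsilyl)oxy]phenyl}hept-2-en-1-yl]-5-methoxy-1,3-bis(methoxymethoxy)benzene | COc1cc(OCOC)c([C@@H](/C=C/C[C@H](O[Si](C)(C)C(C)(C)C)CCc2ccc(O[Si](C)(C)C(C)(C)C)cc2)c2ccc(O[Si](C)(C)C(C)(C)C)cc2)c(OCOC)c1 | intermediate
20 | 2-[(1S,2E,5R)-5-[(tert-butyldimethylsilyl)oxy]-1,7-bis{4-[(tert-butyldimethylsilyl)oxy]phenyl}hept-2-en-1-yl]-4-iodo-5-methoxy-1,3-bis(methoxymethoxy)benzene | COc1cc(OCOC)c([C@@H](/C=C/C[C@H](O[Si](C)(C)C(C)(C)C)CCc2ccc(O[Si](C)(C)C(C)(C)C)cc2)c2ccc(O[Si](C)(C)C(C)(C)C)cc2)c(OCOC)c1I | intermediate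
21 | 4-acetoxystyrene (4-ethenylphenyl acetate) | CC(=O)Oc1ccc(C=C)cc1 | starting material
22 | 4-ethenylphenol (not isolated) | C=Cc1ccc(O)cc1 | intermediate
23 | tert-butyl(4-ethenylphenoxy)dimethylsilane | C=Cc1ccc(O[Si](C)(C)C(C)(C)C)cc1 | intermediate
24 | carbon monoxide | [C-]#[O+] | starting material
25 | (2E)-1-{3-[(1S,2E,5R)-5-[(tert-butyldimethylsilyl)oxy]-1,7-bis{4-[(tert-butyldimethylsilyl)oxy]phenyl}hept-2-en-1-yl]-6-methoxy-2,4-bis(methoxymethoxy)phenyl}-3-{4-[(tert-butyldimethylsilyl)oxy]phenyl}prop-2-en-1-one | COc1cc(OCOC)c([C@@H](/C=C/C[C@H](O[Si](C)(C)C(C)(C)C)CCc2ccc(O[Si](C)(C)C(C)(C)C)cc2)c2ccc(O[Si](C)(C)C(C)(C)C)cc2)c(OCOC)c1C(=O)/C=C/c1ccc(O[Si](C)(C)C(C)(C)C)cc1 | intermediate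
26 | (2E)-1-{3-[(1S,2E,5R)-5-hydroxy-1,7-bis(4-hydroxyphenyl)hept-2-en-1-yl]-6-methoxy-2,4-bis(methoxymethoxy)phenyl}-3-(4-hydroxyphenyl)prop-2-en-1-one | COc1cc(OCOC)c([C@@H](/C=C/C[C@H](O)CCc2ccc(O)cc2)c2ccc(O)cc2)c(OCOC)c1C(=O)/C=C/c1ccc(O)cc1 | intermediate
27 | (2E)-1-{2,4-dihydroxy-3-[(1S,2E,5R)-5-hydroxy-1,7-bis(4-hydroxyphenyl)hept-2-en-1-yl]-6-methoxyphenyl}-3-(4-hydroxyphenyl)prop-2-en-1-one (CNP0177199.3) | COc1cc(O)c([C@@H](/C=C/C[C@H](O)CCc2ccc(O)cc2)c2ccc(O)cc2)c(O)c1C(=O)/C=C/c1ccc(O)cc1 | target

## Step count and risk

Total: 17 steps. Longest linear sequence: 11 steps (steps 1–5, 11–13, 15–17 from 1; the branch from 10 through steps 6–13 and 15–17 is equally long).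

**Step 15 (key step).** The most likely failures are sluggish oxidative addition to the electron-rich, di-ortho-substituted carbon–iodine bond, direct arylation of the styrene without CO uptake, and reductive loss of iodine. Alkene migration by a palladium hydride and slow loss of aryl silyl ethers in hot amine are lesser risks.
Fallback, from 20 (with 6) back to 25, without carbonylation: Heck coupling of bromide 6 with N-methoxy-N-methylacrylamide (Pd(OAc)2, P(o-tol)3, NEt3, DMF, 100 °C) would give the Weinreb amide F1. Iodine–lithium exchange on 20 (n-BuLi, THF, –78 °C) would give the chelated aryllithium F2, and its acylation by F1 should give 25 directly, since the tetrahedral adduct prevents over-addition.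

**Step 11.** The second ortho substituent on the quinone methide and its strong stabilisation by three oxygens may slow the catalysed addition. Uncatalysed background addition, ethanol re-addition and quinone-methide dimerisation could then erode facial selectivity at C7.
Fallback, from 4 and 14 back to 19, setting C7 by conjugate addition instead:
- Horner–Wadsworth–Emmons reaction of 4 with diethyl [(pyridin-2-ylsulfonyl)methyl]phosphonate (NaH, THF) would give the vinyl sulfone F3.
- Rhodium-catalysed asymmetric conjugate addition of {4-[(TBS)oxy]phenyl}boronic acid (Rh(acac)(C2H4)2, the Chiraphos antipode that gives the 2S product, dioxane/H2O) would give the diaryl sulfone F4.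
- Semi-hydrogenation of 14 (H2, Pd/CaCO3 poisoned with Pb(OAc)2, quinoline) would give the alkene F5, and ozonolysis (O3, CH2Cl2, –78 °C; PPh3) the aldehyde F6.
- Julia–Kocienski olefination of F4 with F6 (KN(SiMe3)2, DME, –60 °C → rt) should give the E alkene 19, which also bypasses steps 3–5, 10 and 12.

**Step 8.** Unbranched aliphatic aldehydes are the least selective substrates of acid-catalysed propargylation, so incomplete facial discrimination at C3 is the main risk.
Fallback, from 12 back to 13, by resolution instead of asymmetric C–C bond formation: Corey–Chaykovsky methylenation of 12 (Me3SI, n-BuLi, THF, 0 °C) would give the racemic epoxide F7. Hydrolytic kinetic resolution with (R,R)-(salen)Co(OAc), the acetate of trivalent cobalt with N,N′-bis(3,5-di-tert-butylsalicylidene)-1,2-cyclohexanediamine, and 0.55 equiv of water would leave the (R)-epoxide F8. Opening at the terminal carbon with LiC≡CH and BF3·OEt2 (THF, –78 °C) gives 13 without touching the stereocentre.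

**Step 3.** Over-cleavage to the bis-phenol or stalling short of full conversion would leave a mixture; the margin between the first and second acetal cleavage rests only on chelation.
Fallback, from 4 back to 5, by exhaustive cleavage and selective re-protection: HCl in MeOH at 50 °C would give 2,6-dihydroxy-4-methoxybenzaldehyde F9. One equivalent of MOMCl with i-Pr2NEt (CH2Cl2, 0 °C) should then protect a single hydroxyl, because the two are equivalent and the remaining one is deactivated by its hydrogen bond to the formyl group.

## Further compounds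

F1 | step 15 | (2E)-3-{4-[(tert-butyldimethylsilyl)oxy]phenyl}-N-methoxy-N-methylprop-2-enamide | CON(C)C(=O)/C=C/c1ccc(O[Si](C)(C)C(C)(C)C)cc1
F2 | step 15 | {3-[(1S,2E,5R)-5-[(tert-butyldimethylsilyl)oxy]-1,7-bis{4-[(tert-butyldimethylsilyl)oxy]phenyl}hept-2-en-1-yl]-6-methoxy-2,4-bis(methoxymethoxy)phenyl}lithium | COc1cc(OCOC)c([C@@H](/C=C/C[C@H](O[Si](C)(C)C(C)(C)C)CCc2ccc(O[Si](C)(C)C(C)(C)C)cc2)c2ccc(O[Si](C)(C)C(C)(C)C)cc2)c(OCOC)c1[Li]
F3 | step 11 | 2-({(E)-2-[4-methoxy-2,6-bis(methoxymethoxy)phenyl]ethenyl}sulfonyl)pyridine | COc1cc(OCOC)c(/C=C/S(=O)(=O)c2ccccn2)c(OCOC)c1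
F4 | step 11 | 2-{[(2S)-2-{4-[(tert-butyldimethylsilyl)oxy]phenyl}-2-[4-methoxy-2,6-bis(methoxymethoxy)phenyl]ethyl]sulfonyl}pyridine | COc1cc(OCOC)c([C@@H](CS(=O)(=O)c2ccccn2)c2ccc(O[Si](C)(C)C(C)(C)C)cc2)c(OCOC)c1
F5 | step 11 | tert-butyl{[(3R)-1-{4-[(tert-butyldimethylsilyl)oxy]phenyl}hex-5-en-3-yl]oxy}dimethylsilane | C=CC[C@H](O[Si](C)(C)C(C)(C)C)CCc1ccc(O[Si](C)(C)C(C)(C)C)cc1
F6 | step 11 | (3R)-3-[(tert-butyldimethylsilyl)oxy]-5-{4-[(tert-butyldimethylsilyl)oxy]phenyl}pentanal | O=CC[C@H](O[Si](C)(C)C(C)(C)C)CCc1ccc(O[Si](C)(C)C(C)(C)C)cc1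
F7 | step 8 | tert-butyldimethyl{4-[2-(oxiran-2-yl)ethyl]phenoxy}silane, racemic | C1OC1CCc1ccc(O[Si](C)(C)C(C)(C)C)cc1
F8 | step 8 | tert-butyldimethyl(4-{2-[(2R)-oxiran-2-yl]ethyl}phenoxy)silane | C1[C@H](O1)CCc1ccc(O[Si](C)(C)C(C)(C)C)cc1
F9 | step 3 | 2,6-dihydroxy-4-methoxybenzaldehyde | COc1cc(O)c(C=O)c(O)c1
A1 | alternative 1 | 3-methoxycyclobut-2-en-1-one | COC1=CC(=O)C1
A2 | alternative 1 | {[(3S,4E,7R)-7-[(tert-butyldimethylsilyl)oxy]-3,9-bis{4-[(tert-butyldimethylsilyl)oxy]phenyl}non-4-en-1-yn-1-yl]oxy}tri(propan-2-yl)silane | CC(C)[Si](OC#C[C@@H](/C=C/C[C@H](O[Si](C)(C)C(C)(C)C)CCc1ccc(O[Si](C)(C)C(C)(C)C)cc1)c1ccc(O[Si](C)(C)C(C)(C)C)cc1)(C(C)C)C(C)C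
A3 | alternative 1 | 2-[(1S,2E,5R)-5-[(tert-butyldimethylsilyl)oxy]-1,7-bis{4-[(tert-butyldimethylsilyl)oxy]phenyl}hept-2-en-1-yl]-5-methoxy-3-[(triisopropylsilyl)oxy]phenol | COc1cc(O)c([C@@H](/C=C/C[C@H](O[Si](C)(C)C(C)(C)C)CCc2ccc(O[Si](C)(C)C(C)(C)C)cc2)c2ccc(O[Si](C)(C)C(C)(C)C)cc2)c(O[Si](C(C)C)(C(C)C)C(C)C)c1
A4 | alternative 2 | 2-[(1E)-buta-1,3-dien-1-yl]-5-methoxy-1,3-bis(methoxymethoxy)benzene | COc1cc(OCOC)c(/C=C/C=C)c(OCOC)c1
A5 | alternative 2 | {4-[(tert-butyldimethylsilyl)oxy]phenyl}boronic acid | CC(C)(C)[Si](C)(C)Oc1ccc(B(O)O)cc1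
A6 | alternative 2 | (3R,5E,7S)-7-[4-methoxy-2,6-bis(methoxymethoxy)phenyl]-1,7-bis{4-[(tert-butyldimethylsilyl)oxy]phenyl}hept-5-en-3-ol | COc1cc(OCOC)c([C@@H](/C=C/C[C@H](O)CCc2ccc(O[Si](C)(C)C(C)(C)C)cc2)c2ccc(O[Si](C)(C)C(C)(C)C)cc2)c(OCOC)c1
A7 | alternative 3 | ethyl 2-[(1R,2E,5R)-5-[(tert-butyldimethylsilyl)oxy]-1,7-bis{4-[(tert-butyldimethylsilyl)oxy]phenyl}hept-2-en-1-yl]-5-methoxy-3,7-dioxooct-4-enoate, C2 configuration and enol ether geometry unassigned | CCOC(=O)C([C@@H](/C=C/C[C@H](O[Si](C)(C)C(C)(C)C)CCc1ccc(O[Si](C)(C)C(C)(C)C)cc1)c1ccc(O[Si](C)(C)C(C)(C)C)cc1)C(=O)C=C(OC)CC(C)=O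
A8 | alternative 3 | 1-{2,4-dihydroxy-3-[(1S,2E,5R)-5-[(tert-butyldimethylsilyl)oxy]-1,7-bis{4-[(tert-butyldimethylsilyl)oxy]phenyl}hept-2-en-1-yl]-6-methoxyphenyl}ethan-1-one | COc1cc(O)c([C@@H](/C=C/C[C@H](O[Si](C)(C)C(C)(C)C)CCc2ccc(O[Si](C)(C)C(C)(C)C)cc2)c2ccc(O[Si](C)(C)C(C)(C)C)cc2)c(O)c1C(C)=O
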